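## Structural features

Polyfibrospongol A is a rearranged drimane sesquiterpenoid: a trans-fused decalin (ring A: C1–C5 and C10; ring B: C5–C10) whose C9 carries a methylene (C15) bound to a 2-hydroxy-3-methoxy-5-(methoxycarbonyl)phenyl ring. Four contiguous stereocentres lie on one edge of ring B: quaternary C5 (S, axial methyl C12), C10 (S, axial hydrogen), quaternary C9 (R, axial methyl C14, equatorial arylmethyl) and C8 (S, equatorial methyl C13). C12 and C14 are 1,3-diaxial on the same face, and C13 and C14 are cis. Ring A holds only the exocyclic C4=C11 methylene, directly next to quaternary C5. The fragile groups are this 1,1-disubstituted alkene (acid-induced migration, hydrogenation, electrophilic halogen), the electron-rich free phenol and the methyl ester (hydride, hot alkali). The real difficulty is C9, a quaternary carbon between two stereocentres whose methyl group must sit axial and syn to the C5 methyl. The key step uses exactly this: a linear cyano group fills that axial site at little cost, so C9 enters as a nitrile-stabilised carbanion that already bears C15 and the arene, ring B is closed through the C8–C9 bond, and the nitrile carbon becomes C14 afterwards.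

## Logic of the disconnections

34 to 31: the C4=C11 double bond is cut first (carbonyl olefination), because the exocyclic alkene is the group least able to survive acid, hydrogen or halogen. This leaves ketone 31 and puts every other operation ahead of the alkene. The forward step must methylenate a ketone next to a quaternary carbon without touching the ester or the phenol.

31 to 30 to 29: the ketone and the phenol of 31 are traced to the dioxolane and the methoxymethyl ether of 30, which one acid treatment removes together. The aryl–carboxyl bond of 30 is then cut to give aryl bromide 29. The gain is that no ester is present during the hydride and hydrazine steps, and that the ester position is fixed by a bromine bought with the arene. The demand is that this bromine survives amide bases, the aluminium hydride and hot alkali.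

29 to 27 to 25: no skeletal bond is cut; the C14 methyl is traced through the aldehyde to the nitrile of 25. The reason is that only the cyano group is both small enough for the axial site and able to stabilise a carbanion at C9. The demand is a clean two-stage reduction at a neopentyl, axial carbon.

25 to 23 (key disconnection): the C8–C9 bond is cut and ring B is opened. This removes one ring and two stereocentres and leaves a monocyclic ring A compound. A check of all four centres shows that the sulfonate carbon of 23 must be (R): backside displacement then gives (8S), and the cyano group takes the place of the later C14 methyl. The forward step must give inversion at C8, nitrile axial at C9, and C-alkylation in preference to elimination. C4 must be masked so that no enolate can form at C3.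

23 to 22 to 21 to 15 + 19, and 19 to 18 to 17 to 16: the C9–C15 bond is cut, which makes the route convergent; the arene arrives by alkylation of nitrile 15 with benzylic bromide 19. The C9 configuration of 21 is irrelevant because it is planarised again in the key step. The sulfonate of 23 is traced to the silyl ether of 21, and 19 comes in three routine steps from 16. The phenol is carried as a methoxymethyl ether because it tolerates all bases and leaves in the same acid step as the dioxolane.

15 to 12 to 10 to 9: no skeletal bond is cut; C9 and the nitrile carbon are traced to a vinyl group by hydroboration and oxidation-state adjustment, and the dioxolane to the ketone of 9. The demand is that the ketone is masked before the borane step. With only one carbonyl group in 9 this poses no selectivity problem.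

9 to 7 + 4, and 4 to 3 to 2 to 1: the C5–C6 bond is cut, so C6, C7, C8 and C13 arrive as chiral-pool iodide 4. This replaces a Michael acceptor that would have left a second ketone, which would then need to be told apart from the C4 ketone and reduced enantioselectively. The C8 configuration is bought with 1 and only has to be inverted once, in the key step. The demand is C-alkylation of a tetrasubstituted enolate by an unactivated primary iodide, anti to the neighbouring vinyl group, to set C5.

7 to 5: the C10–vinyl bond is cut by a conjugate-addition transform. Catalytic asymmetric vinylation sets C10, and silylation of the resulting enolate fixes its regiochemistry for the C5 alkylation. The demand is high enantioselectivity with the parent vinyl group on an α-substituted enone.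

## Other disconnections considered

Alternative 1: Ring B is cut at C7–C8 and C9–C10. Forward, a Lewis-acid-promoted exo Diels–Alder reaction joins the ring A diene A1 (C10=C5–C6=C7, silyl ether at C4) with tiglic aldehyde A2 (C8 and C9) to give octalin aldehyde A3.
- In favour: two bonds, ring B and the three centres C8, C9 and C10 would form in one step from two small fragments. The cis C13/C14 pair follows stereospecifically from the E geometry of A2. C14 arrives as a methyl group and C15 as a formyl group ready for aryl-metal addition and benzylic deoxygenation, so no nitrile-to-methyl detour is needed. On convergence and on C14 this alternative is the better one.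
- Against: A2 is a trisubstituted, α-branched and therefore sluggish dienophile, and A1 is an acid-sensitive diene with an ionisable allylic ether. The step needs regio-, exo- and facial control at once, the last from a C4 stereocentre that must first be made enantioenriched and is destroyed later. A3 also still lacks the angular C12 methyl, since C5 is an alkene carbon. A hydroxyl-directed cyclopropanation and reductive opening from the C4 oxygen of A3 would deliver carbon to the face that gives the cis ring fusion, so C4 would have to be inverted first.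
- Comparison: the chosen plan fixes the trans C5/C10 pair in its first two C–C bond formations, whereas here the ring fusion is still open after the key step. A concerted cycloaddition and an SN2 ring closure are equally stereospecific for C8. The shorter approach to the bicycle is offset by the steps for C12, C4 and the arene, so the two plans should be of similar length.

Alternative 2: Both rings are opened by cutting C5–C10 and C3–C4. Forward, a Lewis-acid-promoted intramolecular Diels–Alder reaction of trienal A4 adds the (E)-3-methyl enal (C4, C5) across the terminal diene (C10, C1, C2, C3) through the tether C6–C9, giving trans-fused octalin aldehyde A5.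
- In favour: two rings, two bonds and quaternary C5 form in the last skeletal step. The complete arene including the ester is carried, so no late carbonylation is needed. C11 arrives as a formyl carbon that reduction and elimination would turn into the exocyclic methylene. In convergence and complexity gained per step it is better than the chosen plan. In control of the trans ring fusion it is about equal.
- Against: A4 must hold the C8/C9 pair, one of them quaternary, in an open chain where no ring biases their formation. A β,β-disubstituted enal is a poor dienophile for making a quaternary centre. In the trans-fused transition state the axial C9 substituent faces the developing C5 methyl, and here it must be a methyl group and not a cyano group, which raises the barrier. The aluminium Lewis acid threatens the methoxymethyl ether, and C1=C2 must be hydrogenated before the methylene is made.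
- Comparison: both plans rely on the same chair preference (small group axial at C9), the chosen one with the smaller group. The chosen plan builds the C8/C9 pair on a pre-formed ring A, which is the safer setting. The elegance of the last step is likely consumed by the acyclic stereocontrol needed for A4, so no gain in step count is expected.

Alternative 3: Ring A is cut at C2–C3 and C4–C5. Forward, a Lewis-acid-promoted Diels–Alder reaction of acrolein A7 (C3, C4) with the ring B diene A6 (C2=C1–C10=C5) gives the 1(10)-ene aldehyde A8 with quaternary C5.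
- In favour: a cheap two-carbon dienophile, ring A and C5 in one step, and C11 again as a formyl carbon. The C8/C9 pair of the ring B fragment could be assembled on a cyclohexenone. Hydrogenation of C1=C10 from the face opposite the two β methyl groups should give the trans fusion and would remove the benzyl ether in the same operation. On step economy this plan is the better one on paper.
- Against: the reacting diene terminus C5 is fully substituted and its methyl group is cis to the vinyl group, so the s-cis conformer suffers the clash known from Z-substituted dienes. The neighbouring quaternary C9 twists the vinyl group further. The dienophile must bond to C5 on the face of the arylmethyl group for C12 to end up syn to C14, and allylic strain may place exactly that large group pseudo-axial, so the facial outcome is uncertain. C10 is left to a later hydrogenation.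
- Comparison: it equals the chosen plan in avoiding late aromatic functionalisation only if the ester tolerates the Lewis acid. On structure and mechanism the chosen plan is safer, because its two critical selectivities (inversion at C8, nitrile axial at C9) follow from well-defined transition states, whereas here both reactivity and face selectivity of the cycloaddition are doubtful.

Key step: step 15

Assumption: the antipode of the chiral phosphoramidite in step 4 is chosen so that vinyl is delivered to give (S)-configured C10; the sense of induction has to be confirmed on the first run, and all later centres are relayed from C10 and from (R)-configured 1.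

## Route

Step 1
Reactants: 1 (R)-butane-1,3-diol
Product: 2 (R)-3-hydroxybutyl 4-methylbenzenesulfonate
Conditions: TsCl (1.0 equiv), pyridine, CH2Cl2, −20 → 0 °C
Reagents that add atoms: 4-methylbenzenesulfonyl chloride (TsCl), Cc1ccc(cc1)S(=O)(=O)Cl
Why: Selective monosulfonylation of a 1,3-diol, the unhindered primary hydroxyl reacting much faster than the secondary one at low temperature; the stereocentre is not touched.

Step 2
Reactants: 2 (R)-3-hydroxybutyl 4-methylbenzenesulfonate
Product: 3 (R)-3-[(tert-butyldiphenylsilyl)oxy]butyl 4-methylbenzenesulfonate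
Conditions: TBDPSCl, imidazole, DMF, rt
Reagents that add atoms: tert-butyl(chloro)diphenylsilane (TBDPSCl), CC(C)(C)[Si](Cl)(c1ccccc1)c1ccccc1
Why: Standard silylation of a secondary alcohol; the bulky, acid-tolerant silyl ether is chosen to survive the Lewis-acid ketalisation, the borane and the amide bases that follow.

Step 3
Reactants: 3 (R)-3-[(tert-butyldiphenylsilyl)oxy]butyl 4-methylbenzenesulfonate
Product: 4 (R)-tert-butyl[(4-iodobutan-2-yl)oxy]diphenylsilane
Conditions: NaI, acetone, reflux
Reagents that add atoms: sodium iodide, [Na+].[I-]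
Why: Finkelstein exchange (SN2) at the primary carbon gives the more reactive alkylating agent; the secondary stereocentre is remote from the reacting carbon.

Step 4
Reactants: 5 2-methylcyclohex-2-en-1-one
Product: 7 (S)-trimethyl[(2-methyl-3-vinylcyclohex-1-en-1-yl)oxy]silane, via dimethylaluminium enolate 6 (not isolated)
Conditions: CH2=CHMgBr, Me2AlCl, Et2O, 0 °C; then 5, CuTC (copper thiophene-2-carboxylate, 5 mol %), chiral BINOL-derived phosphoramidite (10 mol %), Et2O, −30 °C; then TMSOTf, −30 → 0 °C
Reagents that add atoms: vinylmagnesium bromide, C=C[Mg]Br; trimethylsilyl trifluoromethanesulfonate (TMSOTf), C[Si](C)(C)OS(=O)(=O)C(F)(F)F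
Why: Copper-catalysed asymmetric conjugate addition of an organoaluminium reagent to an α-substituted cyclic enone, the mixed alane transferring its alkenyl group in preference to methyl; the chiral phosphoramidite complex of monovalent copper selects the enone face and so sets C10 (S). Silylation of the aluminium enolate fixes the regiodefined tetrasubstituted enol ether.

Step 5
Reactants: 7 (S)-trimethyl[(2-methyl-3-vinylcyclohex-1-en-1-yl)oxy]silane; 4 (R)-tert-butyl[(4-iodobutan-2-yl)oxy]diphenylsilane
Product: 9 (2S,3S)-2-{(3R)-3-[(tert-butyldiphenylsilyl)oxy]butyl}-2-methyl-3-vinylcyclohexan-1-one, via lithium enolate 8 (not isolated)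
Conditions: MeLi, THF, 0 °C → rt; then DMPU, 4, −78 → 0 °C
Reagents that add atoms: none
Why: MeLi cleaves the silyl enol ether to the regiodefined lithium enolate, which is C-alkylated by the primary iodide (SN2) in the presence of DMPU. The electrophile enters anti to the pseudo-axial vinyl group on C10, so the new chain is trans to vinyl and C5 is set (S).

Step 6
Reactants: 9 (2S,3S)-2-{(3R)-3-[(tert-butyldiphenylsilyl)oxy]butyl}-2-methyl-3-vinylcyclohexan-1-one
Product: 10 tert-butyl({(2R)-4-[(6S,7S)-6-methyl-7-vinyl-1,4-dioxaspiro[4.5]decan-6-yl]butan-2-yl}oxy)diphenylsilane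
Conditions: (TMSOCH2)2, TMSOTf (5 mol %), CH2Cl2, −78 → −20 °C
Reagents that add atoms: 1,2-bis(trimethylsilyloxy)ethane, C[Si](C)(C)OCCO[Si](C)(C)C
Why: Aprotic TMSOTf-catalysed ketalisation, effective for hindered ketones and harmless to the silyl ether and the vinyl group; there is no second carbonyl group to compete.

Step 7
Reactants: 10 tert-butyl({(2R)-4-[(6S,7S)-6-methyl-7-vinyl-1,4-dioxaspiro[4.5]decan-6-yl]butan-2-yl}oxy)diphenylsilane
Product: 12 2-[(6S,7S)-6-{(3R)-3-[(tert-butyldiphenylsilyl)oxy]butyl}-6-methyl-1,4-dioxaspiro[4.5]decan-7-yl]ethan-1-ol, via alkylborane 11 (not isolated)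
Conditions: 9-BBN, THF, 0 °C → rt; then NaOH, H2O2, 0 °C → rt
Reagents that add atoms: hydrogen peroxide, OO
Why: Anti-Markovnikov hydroboration–oxidation of the only alkene, a monosubstituted one; no stereocentre is formed or touched.

Step 8
Reactants: 12 2-[(6S,7S)-6-{(3R)-3-[(tert-butyldiphenylsilyl)oxy]butyl}-6-methyl-1,4-dioxaspiro[4.5]decan-7-yl]ethan-1-ol
Product: 15 2-[(6S,7S)-6-{(3R)-3-[(tert-butyldiphenylsilyl)oxy]butyl}-6-methyl-1,4-dioxaspiro[4.5]decan-7-yl]acetonitrile, via aldehyde 13 (not isolated), via aldimine 14 (not isolated)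
Conditions: TEMPO (10 mol %), PhI(OAc)2 (2.5 equiv), NH4OAc, MeCN/H2O, rt
Reagents that add atoms: ammonium acetate, CC(=O)[O-].[NH4+]
Why: One-flask oxidative conversion of a primary alcohol into a nitrile: oxoammonium oxidation to the aldehyde, condensation with ammonia and a second oxidation of the N–H aldimine. C10 is β to the carbonyl carbon and cannot epimerise.

Step 9
Reactants: 16 5-bromo-2-hydroxy-3-methoxybenzaldehyde
Product: 17 5-bromo-3-methoxy-2-(methoxymethoxy)benzaldehyde
Conditions: MOMCl, iPr2NEt, CH2Cl2, 0 °C → rt
Reagents that add atoms: chloromethyl methyl ether (MOMCl), COCCl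
Why: O-alkylation of the phenol; the methoxymethyl ether is stable to all later bases and is removed by the same acid that opens the dioxolane.

Step 10
Reactants: 17 5-bromo-3-methoxy-2-(methoxymethoxy)benzaldehyde
Product: 18 [5-bromo-3-methoxy-2-(methoxymethoxy)phenyl]methanol
Conditions: NaBH4, MeOH, 0 °C
Reagents that add atoms: none
Why: Chemoselective hydride reduction of the aldehyde; aryl bromide and acetal are inert.

Step 11
Reactants: 18 [5-bromo-3-methoxy-2-(methoxymethoxy)phenyl]methanol
Product: 19 5-bromo-1-(bromomethyl)-3-methoxy-2-(methoxymethoxy)benzene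
Conditions: CBr4, PPh3, CH2Cl2, 0 °C
Reagents that add atoms: carbon tetrabromide, BrC(Br)(Br)Br
Why: Appel bromination under neutral conditions, which spares the acid-labile methoxymethyl ether; the bromide is used directly.

Step 12
Reactants: 15 2-[(6S,7S)-6-{(3R)-3-[(tert-butyldiphenylsilyl)oxy]butyl}-6-methyl-1,4-dioxaspiro[4.5]decan-7-yl]acetonitrile; 19 5-bromo-1-(bromomethyl)-3-methoxy-2-(methoxymethoxy)benzene
Product: 21 3-[5-bromo-3-methoxy-2-(methoxymethoxy)phenyl]-2-[(6S,7S)-6-{(3R)-3-[(tert-butyldiphenylsilyl)oxy]butyl}-6-methyl-1,4-dioxaspiro[4.5]decan-7-yl]propanenitrile (both C2 epimers), via lithiated nitrile 20 (not isolated)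
Conditions: LiN(iPr)2, THF, −78 °C; then 19, −78 → −40 °C
Reagents that add atoms: none
Why: α-Alkylation of a nitrile-stabilised carbanion with a benzylic bromide forms the C9–C15 bond. C9 is left as an epimer mixture on purpose, because it is planarised again in step 15.

Step 13
Reactants: 21 3-[5-bromo-3-methoxy-2-(methoxymethoxy)phenyl]-2-[(6S,7S)-6-{(3R)-3-[(tert-butyldiphenylsilyl)oxy]butyl}-6-methyl-1,4-dioxaspiro[4.5]decan-7-yl]propanenitrile
Product: 22 3-[5-bromo-3-methoxy-2-(methoxymethoxy)phenyl]-2-{(6S,7S)-6-[(3R)-3-hydroxybutyl]-6-methyl-1,4-dioxaspiro[4.5]decan-7-yl}propanenitrile (both C2 epimers)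
Conditions: Bu4NF·3H2O, THF, rt → 45 °C
Reagents that add atoms: none
Why: Fluoride cleavage of the Si–O bond; ketal, methoxymethyl ether, aryl bromide and nitrile are inert and the C–O bond at C8 is not touched.

Step 14
Reactants: 22 3-[5-bromo-3-methoxy-2-(methoxymethoxy)phenyl]-2-{(6S,7S)-6-[(3R)-3-hydroxybutyl]-6-methyl-1,4-dioxaspiro[4.5]decan-7-yl}propanenitrile
Product: 23 (2R)-4-[(6S,7S)-7-{2-[5-bromo-3-methoxy-2-(methoxymethoxy)phenyl]-1-cyanoethyl}-6-methyl-1,4-dioxaspiro[4.5]decan-6-yl]butan-2-yl 4-methylbenzenesulfonate (both epimers at the cyano-bearing carbon)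
Conditions: TsCl, Et3N, DMAP (cat.), CH2Cl2, 0 °C → rt
Reagents that add atoms: 4-methylbenzenesulfonyl chloride (TsCl), Cc1ccc(cc1)S(=O)(=O)Cl
Why: Sulfonylation takes place at oxygen, so the (R) configuration at C8 is retained and the centre is armed for one clean inversion.

Step 15
Reactants: 23 (2R)-4-[(6S,7S)-7-{2-[5-bromo-3-methoxy-2-(methoxymethoxy)phenyl]-1-cyanoethyl}-6-methyl-1,4-dioxaspiro[4.5]decan-6-yl]butan-2-yl 4-methylbenzenesulfonate
Product: 25 (5S,8S,9S,10S)-9-{[5-bromo-3-methoxy-2-(methoxymethoxy)phenyl]methyl}-4,4-(ethylenedioxy)-5,8-dimethyl-trans-decalin-9-carbonitrile (skeleton numbering), via potassium keteniminate 24 (not isolated)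
Conditions: KN(SiMe3)2 (1.3 equiv), THF (0.02 M), −78 °C → rt
Reagents that add atoms: none
Why: KN(SiMe3)2 removes the C9 proton of either epimer of 23 to give the planar N-potassiated keteniminate 24, so the C9 configuration of the substrate is irrelevant. The carbanion carbon then displaces the C8 tosylate in an intramolecular SN2 reaction; the closest known reaction type is the cycloalkylation of nitrile-stabilised carbanions with secondary sulfonates to give cyclohexanecarbonitriles with a quaternary carbon. Ring B closes in the 6-exo-tet mode, the leaving group lying outside the forming ring and collinear with the incoming C9. C8 is controlled by the substrate: backside attack inverts the (R)-sulfonate to (8S), which places the C8 methyl equatorial in the chair transition state. C9 is controlled by that chair on the trans-substituted ring A: whatever ends up axial at C9 is 1,3-diaxial to the axial C5 methyl, a site the linear cyano group tolerates far better than the arylmethyl group, so the nitrile goes axial and the arylmethyl group equatorial (9S). The step needs C-alkylation to beat E2 loss of the tosylate and intermolecular alkylation; the six-membered transition state, high dilution, low starting temperature and the hindered non-nucleophilic base serve this. The dioxolane removes the only other acidic site (C3) that could have competed.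

Step 16
Reactants: 25 (5S,8S,9S,10S)-9-{[5-bromo-3-methoxy-2-(methoxymethoxy)phenyl]methyl}-4,4-(ethylenedioxy)-5,8-dimethyl-trans-decalin-9-carbonitrile
Product: 27 (5S,8S,9S,10S)-9-{[5-bromo-3-methoxy-2-(methoxymethoxy)phenyl]methyl}-4,4-(ethylenedioxy)-5,8-dimethyl-trans-decalin-9-carbaldehyde, via N-aluminio aldimine 26 (not isolated)
Conditions: iBu2AlH, toluene, −78 → 0 °C; then aq. citric acid, 0 °C
Reagents that add atoms: water, O
Why: Partial reduction of a nitrile: hydroalumination stops at the N-aluminio aldimine, which mild aqueous acid hydrolyses to the aldehyde without opening the ketal or the methoxymethyl ether; quaternary C9 cannot epimerise.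

Step 17
Reactants: 27 (5S,8S,9S,10S)-9-{[5-bromo-3-methoxy-2-(methoxymethoxy)phenyl]methyl}-4,4-(ethylenedioxy)-5,8-dimethyl-trans-decalin-9-carbaldehyde
Product: 29 (5S,8S,9R,10S)-9-{[5-bromo-3-methoxy-2-(methoxymethoxy)phenyl]methyl}-4,4-(ethylenedioxy)-5,8,9-trimethyl-trans-decalin, via hydrazone 28 (not isolated)
Conditions: N2H4·H2O, KOH, diethylene glycol, 130 °C, then 200 °C
Reagents that add atoms: none
Why: Wolff–Kishner reduction: hydrazone formation, then base-induced loss of N2, turns the formyl group into the C14 methyl. Ketal, methoxymethyl ether and the electron-rich aryl bromide are stable to hot alkali, and the descriptor at C9 changes to R only through the priority change.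

Step 18
Reactants: 29 (5S,8S,9R,10S)-9-{[5-bromo-3-methoxy-2-(methoxymethoxy)phenyl]methyl}-4,4-(ethylenedioxy)-5,8,9-trimethyl-trans-decalin
Product: 30 methyl 3-{[(5S,8S,9R,10S)-4,4-(ethylenedioxy)-5,8,9-trimethyl-trans-decalin-9-yl]methyl}-5-methoxy-4-(methoxymethoxy)benzoate
Conditions: Pd(OAc)2 (5 mol %), Xantphos (10 mol %), CO (1 atm), Et3N, MeOH, 70 °C
Reagents that add atoms: carbon monoxide, [C-]#[O+]; methanol, CO
Why: Palladium-catalysed methoxycarbonylation of an aryl bromide: oxidative addition to zerovalent palladium, CO insertion and methanolysis of the acyl complex. The ester position is fixed by the bromine present since 16.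

Step 19
Reactants: 30 methyl 3-{[(5S,8S,9R,10S)-4,4-(ethylenedioxy)-5,8,9-trimethyl-trans-decalin-9-yl]methyl}-5-methoxy-4-(methoxymethoxy)benzoate
Product: 31 methyl 4-hydroxy-3-methoxy-5-{[(5S,8S,9R,10S)-5,8,9-trimethyl-4-oxo-trans-decalin-9-yl]methyl}benzoate
Conditions: 3 M aq. HCl, THF/MeOH, 50 °C
Reagents that add atoms: water, O
Why: Acid hydrolysis cleaves the dioxolane and the methoxymethyl acetal in one operation. The methanol co-solvent keeps the methyl ester intact, and quaternary C5 next to the ketone cannot epimerise.

Step 20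
Reactants: 31 methyl 4-hydroxy-3-methoxy-5-{[(5S,8S,9R,10S)-5,8,9-trimethyl-4-oxo-trans-decalin-9-yl]methyl}benzoate
Product: 34 polyfibrospongol A, methyl 4-hydroxy-3-methoxy-5-{[(1R,2S,4aS,8aS)-1,2,4a-trimethyl-5-methylidenedecahydronaphthalen-1-yl]methyl}benzoate, via ketone phenoxide 32 (not isolated), via product phenoxide 33 (not isolated)
Conditions: KN(SiMe3)2 (1.0 equiv), THF, 0 °C; then Ph3P=CH2 [from Ph3PCH3Br, KN(SiMe3)2] (4 equiv), THF/toluene, 0 → 70 °C; aq. NH4Cl
Reagents that add atoms: methyltriphenylphosphonium bromide, C[P+](c1ccccc1)(c1ccccc1)c1ccccc1.[Br-]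
Why: Wittig methylenation of the hindered C4 ketone with excess alkoxide-free ylide. Prior conversion of the phenol into its potassium salt keeps the ylide from being protonated and, through donation from the para oxygen, lowers the electrophilicity of the ester so that the ketone reacts first. The acid-sensitive alkene is made last and no stereocentre is affected.

## Compound list

1 | (R)-butane-1,3-diol | C[C@@H](O)CCO | starting material
2 | (R)-3-hydroxybutyl 4-methylbenzenesulfonate | C[C@@H](O)CCOS(=O)(=O)c1ccc(C)cc1 | intermediate
3 | (R)-3-[(tert-butyldiphenylsilyl)oxy]butyl 4-methylbenzenesulfonate | C[C@@H](O[Si](c1ccccc1)(c2ccccc2)C(C)(C)C)CCOS(=O)(=O)c3ccc(C)cc3 | intermediate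
4 | (R)-tert-butyl[(4-iodobutan-2-yl)oxy]diphenylsilane | C[C@@H](O[Si](c1ccccc1)(c2ccccc2)C(C)(C)C)CCI | intermediate
5 | 2-methylcyclohex-2-en-1-one | CC1=CCCCC1=O | starting material
6 | dimethylaluminium (S)-2-methyl-3-vinylcyclohex-1-en-1-olate | C=C[C@@H]1CCCC(O[Al](C)C)=C1C | intermediate (not isolated)
7 | (S)-trimethyl[(2-methyl-3-vinylcyclohex-1-en-1-yl)oxy]silane | C=C[C@@H]1CCCC(O[Si](C)(C)C)=C1C | intermediate
8 | lithium (S)-2-methyl-3-vinylcyclohex-1-en-1-olate | C=C[C@@H]1CCCC([O-])=C1C.[Li+] | intermediate (not isolated)
9 | (2S,3S)-2-{(3R)-3-[(tert-butyldiphenylsilyl)oxy]butyl}-2-methyl-3-vinylcyclohexan-1-one | C=C[C@@H]1CCCC(=O)[C@@]1(C)CC[C@@H](C)O[Si](c2ccccc2)(c3ccccc3)C(C)(C)C | intermediate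
10 | tert-butyl({(2R)-4-[(6S,7S)-6-methyl-7-vinyl-1,4-dioxaspiro[4.5]decan-6-yl]butan-2-yl}oxy)diphenylsilane | C=C[C@@H]1CCCC2(OCCO2)[C@@]1(C)CC[C@@H](C)O[Si](c3ccccc3)(c4ccccc4)C(C)(C)C | intermediate
11 | 9-{2-[(6S,7R)-6-{(3R)-3-[(tert-butyldiphenylsilyl)oxy]butyl}-6-methyl-1,4-dioxaspiro[4.5]decan-7-yl]ethyl}-9-borabicyclo[3.3.1]nonane | C1CCC2CCCC1B2CC[C@@H]3CCCC4(OCCO4)[C@@]3(C)CC[C@@H](C)O[Si](c5ccccc5)(c6ccccc6)C(C)(C)C | intermediate (not isolated)
12 | 2-[(6S,7S)-6-{(3R)-3-[(tert-butyldiphenylsilyl)oxy]butyl}-6-methyl-1,4-dioxaspiro[4.5]decan-7-yl]ethan-1-ol | OCC[C@@H]1CCCC2(OCCO2)[C@@]1(C)CC[C@@H](C)O[Si](c3ccccc3)(c4ccccc4)C(C)(C)C | intermediate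
13 | 2-[(6S,7S)-6-{(3R)-3-[(tert-butyldiphenylsilyl)oxy]butyl}-6-methyl-1,4-dioxaspiro[4.5]decan-7-yl]acetaldehyde | O=CC[C@@H]1CCCC2(OCCO2)[C@@]1(C)CC[C@@H](C)O[Si](c3ccccc3)(c4ccccc4)C(C)(C)C | intermediate (not isolated)
14 | 2-[(6S,7S)-6-{(3R)-3-[(tert-butyldiphenylsilyl)oxy]butyl}-6-methyl-1,4-dioxaspiro[4.5]decan-7-yl]ethan-1-imine | N=CC[C@@H]1CCCC2(OCCO2)[C@@]1(C)CC[C@@H](C)O[Si](c3ccccc3)(c4ccccc4)C(C)(C)C | intermediate (not isolated)
15 | 2-[(6S,7S)-6-{(3R)-3-[(tert-butyldiphenylsilyl)oxy]butyl}-6-methyl-1,4-dioxaspiro[4.5]decan-7-yl]acetonitrile | N#CC[C@@H]1CCCC2(OCCO2)[C@@]1(C)CC[C@@H](C)O[Si](c3ccccc3)(c4ccccc4)C(C)(C)C | intermediate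
16 | 5-bromo-2-hydroxy-3-methoxybenzaldehyde | O=Cc1cc(Br)cc(OC)c1O | starting material
17 | 5-bromo-3-methoxy-2-(methoxymethoxy)benzaldehyde | O=Cc1cc(Br)cc(OC)c1OCOC | intermediate
18 | [5-bromo-3-methoxy-2-(methoxymethoxy)phenyl]methanol | OCc1cc(Br)cc(OC)c1OCOC | intermediate
19 | 5-bromo-1-(bromomethyl)-3-methoxy-2-(methoxymethoxy)benzene | BrCc1cc(Br)cc(OC)c1OCOC | intermediate
20 | lithium keteniminate of nitrile 15 | [Li+].[N-]=C=C[C@@H]1CCCC2(OCCO2)[C@@]1(C)CC[C@@H](C)O[Si](c3ccccc3)(c4ccccc4)C(C)(C)C | intermediate (not isolated)
21 | 3-[5-bromo-3-methoxy-2-(methoxymethoxy)phenyl]-2-[(6S,7S)-6-{(3R)-3-[(tert-butyldiphenylsilyl)oxy]butyl}-6-methyl-1,4-dioxaspiro[4.5]decan-7-yl]propanenitrile (both C2 epimers) | N#CC(Cc1cc(Br)cc(OC)c1OCOC)[C@@H]2CCCC3(OCCO3)[C@@]2(C)CC[C@@H](C)O[Si](c4ccccc4)(c5ccccc5)C(C)(C)C | intermediate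
22 | 3-[5-bromo-3-methoxy-2-(methoxymethoxy)phenyl]-2-{(6S,7S)-6-[(3R)-3-hydroxybutyl]-6-methyl-1,4-dioxaspiro[4.5]decan-7-yl}propanenitrile (both C2 epimers) | N#CC(Cc1cc(Br)cc(OC)c1OCOC)[C@@H]2CCCC3(OCCO3)[C@@]2(C)CC[C@@H](C)O | intermediate
23 | (2R)-4-[(6S,7S)-7-{2-[5-bromo-3-methoxy-2-(methoxymethoxy)phenyl]-1-cyanoethyl}-6-methyl-1,4-dioxaspiro[4.5]decan-6-yl]butan-2-yl 4-methylbenzenesulfonate (both epimers at the cyano-bearing carbon) | N#CC(Cc1cc(Br)cc(OC)c1OCOC)[C@@H]2CCCC3(OCCO3)[C@@]2(C)CC[C@@H](C)OS(=O)(=O)c4ccc(C)cc4 | intermediate (precursor of the key step)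
24 | potassium keteniminate of 23 | [K+].[N-]=C=C(Cc1cc(Br)cc(OC)c1OCOC)[C@@H]2CCCC3(OCCO3)[C@@]2(C)CC[C@@H](C)OS(=O)(=O)c4ccc(C)cc4 | intermediate (not isolated)
25 | (5S,8S,9S,10S)-9-{[5-bromo-3-methoxy-2-(methoxymethoxy)phenyl]methyl}-4,4-(ethylenedioxy)-5,8-dimethyl-trans-decalin-9-carbonitrile | O1CCOC12CCC[C@H]3[C@](C#N)(Cc4cc(Br)cc(OC)c4OCOC)[C@@H](C)CC[C@]23C | intermediate (product of the key step)
26 | N-(diisobutylaluminio)aldimine of 27 | O1CCOC12CCC[C@H]3[C@](C=N[Al](CC(C)C)CC(C)C)(Cc4cc(Br)cc(OC)c4OCOC)[C@@H](C)CC[C@]23C | intermediate (not isolated)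
27 | (5S,8S,9S,10S)-9-{[5-bromo-3-methoxy-2-(methoxymethoxy)phenyl]methyl}-4,4-(ethylenedioxy)-5,8-dimethyl-trans-decalin-9-carbaldehyde | O1CCOC12CCC[C@H]3[C@](C=O)(Cc4cc(Br)cc(OC)c4OCOC)[C@@H](C)CC[C@]23C | intermediate
28 | hydrazone of aldehyde 27 | O1CCOC12CCC[C@H]3[C@](C=NN)(Cc4cc(Br)cc(OC)c4OCOC)[C@@H](C)CC[C@]23C | intermediate (not isolated)
29 | (5S,8S,9R,10S)-9-{[5-bromo-3-methoxy-2-(methoxymethoxy)phenyl]methyl}-4,4-(ethylenedioxy)-5,8,9-trimethyl-trans-decalin | O1CCOC12CCC[C@H]3[C@](C)(Cc4cc(Br)cc(OC)c4OCOC)[C@@H](C)CC[C@]23C | intermediate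
30 | methyl 3-{[(5S,8S,9R,10S)-4,4-(ethylenedioxy)-5,8,9-trimethyl-trans-decalin-9-yl]methyl}-5-methoxy-4-(methoxymethoxy)benzoate | O1CCOC12CCC[C@H]3[C@](C)(Cc4cc(C(=O)OC)cc(OC)c4OCOC)[C@@H](C)CC[C@]23C | intermediate
31 | methyl 4-hydroxy-3-methoxy-5-{[(5S,8S,9R,10S)-5,8,9-trimethyl-4-oxo-trans-decalin-9-yl]methyl}benzoate | O=C1CCC[C@H]2[C@](C)(Cc3cc(C(=O)OC)cc(OC)c3O)[C@@H](C)CC[C@]12C | intermediate
32 | potassium phenoxide of ketone 31 | O=C1CCC[C@H]2[C@](C)(Cc3cc(C(=O)OC)cc(OC)c3[O-])[C@@H](C)CC[C@]12C.[K+] | intermediate (not isolated)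
33 | potassium phenoxide of 34 | C=C1CCC[C@H]2[C@](C)(Cc3cc(C(=O)OC)cc(OC)c3[O-])[C@@H](C)CC[C@]12C.[K+] | intermediate (not isolated)
34 | polyfibrospongol A, methyl 4-hydroxy-3-methoxy-5-{[(1R,2S,4aS,8aS)-1,2,4a-trimethyl-5-methylidenedecahydronaphthalen-1-yl]methyl}benzoate | C=C1CCC[C@H]2[C@](C)(Cc3cc(C(=O)OC)cc(OC)c3O)[C@@H](C)CC[C@]12C | target

## Step count and least certain steps

Total step count: 20. Longest linear sequence: 16 steps (steps 1–3, 5–8 and 12–20).

Step 15 (key step). The most likely failure is E2 loss of the secondary tosylate competing with C-alkylation, because the attacking carbon is fully substituted and the electrophilic carbon is secondary. A second risk is incomplete preference for the axial nitrile if the transition state departs from the chair. The fallback reverses the order of the two bond formations at C9. It sets out from 15: fluoride desilylation should give 2-{(6S,7S)-6-[(3R)-3-hydroxybutyl]-6-methyl-1,4-dioxaspiro[4.5]decan-7-yl}acetonitrile F4, and tosylation its sulfonate (2R)-4-[(6S,7S)-7-(cyanomethyl)-6-methyl-1,4-dioxaspiro[4.5]decan-6-yl]butan-2-yl 4-methylbenzenesulfonate F5. KN(SiMe3)2 would then close ring B with the less hindered secondary carbanion, again with inversion at C8, to (5S,8S,10S)-4,4-(ethylenedioxy)-5,8-dimethyl-trans-decalin-9-carbonitrile F6 (C9 epimers). Deprotonation of F6 with LiN(iPr)2 and alkylation with 19 returns to the route at 25; the electrophile should enter from the equatorial direction because the axial one is blocked by the C5 methyl.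

Step 4. What may go wrong is insufficient enantioselectivity, or competing methyl transfer, with the small parent vinyl group on an α-substituted enone, since the catalyst has little to grip. The fallback changes metal and mechanism and sets out from 5: a rhodium-catalysed Hayashi–Miyaura 1,4-addition of CH2=CHBF3K ([RhCl(cod)]2, BINAP, Et3N, toluene/H2O, 100 °C) should give (3S)-2-methyl-3-vinylcyclohexan-1-one F1 as a mixture at C2, which does not matter. Silylation under equilibrating conditions (TMSCl, NaI, Et3N, MeCN) toward the more substituted enol ether comes back to the route at 7.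

Step 5. The risk is slow C-alkylation of the tetrasubstituted enolate by an unactivated iodide, which gives time for proton transfer to the product, over-alkylation at C3 and O-alkylation. The fallback sets out from 7 and uses a Michael acceptor. Mukaiyama–Michael addition to methyl vinyl ketone (BF3·OEt2, CH2Cl2, −78 °C) should give (2S,3S)-2-methyl-2-(3-oxobutyl)-3-vinylcyclohexan-1-one F2. Reduction of the unhindered methyl ketone with an (R)-selective alcohol dehydrogenase (NADP+, iPrOH, buffer) should give (2S,3S)-2-[(3R)-3-hydroxybutyl]-2-methyl-3-vinylcyclohexan-1-one F3. Silylation (TBDPSCl, imidazole) returns to the route at 9.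

Step 17. Hydrazone formation at the neopentyl, axial aldehyde may stall, or the aryl bromide may be lost by reduction under hot alkaline hydrazine. The fallback avoids hydrazine and sets out from 27: NaBH4 should give (5S,8S,9S,10S)-9-{[5-bromo-3-methoxy-2-(methoxymethoxy)phenyl]methyl}-4,4-(ethylenedioxy)-9-(hydroxymethyl)-5,8-dimethyl-trans-decalin F7. Tf2O/pyridine would convert it into the corresponding trifluoromethanesulfonate, [(5S,8S,9S,10S)-9-{[5-bromo-3-methoxy-2-(methoxymethoxy)phenyl]methyl}-4,4-(ethylenedioxy)-5,8-dimethyl-trans-decalin-9-yl]methyl trifluoromethanesulfonate F8. Hydride displacement with LiEt3BH (THF, 0 °C → rt) comes back to the route at 29.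

Step 20. The ylide may be acylated by the ester at the temperature the hindered ketone needs, despite the phenoxide. The fallback changes the order so that no ester is present during the olefination, and sets out from 29. Aqueous HCl should give (5S,8S,9R,10S)-9-[(5-bromo-2-hydroxy-3-methoxyphenyl)methyl]-5,8,9-trimethyl-trans-decalin-4-one F9. Wittig methylenation of its potassium salt should give 4-bromo-2-methoxy-6-{[(1R,2S,4aS,8aS)-1,2,4a-trimethyl-5-methylidenedecahydronaphthalen-1-yl]methyl}phenol F10. Palladium-catalysed methoxycarbonylation of the bromophenol (Pd(OAc)2, dppf, CO, Et3N, MeOH/DMSO, 80 °C) then comes back to the route at 34.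

## Further compounds

F1 | step 4 | (3S)-2-methyl-3-vinylcyclohexan-1-one (C2 epimer mixture) | C=C[C@@H]1CCCC(=O)C1C
F2 | step 5 | (2S,3S)-2-methyl-2-(3-oxobutyl)-3-vinylcyclohexan-1-one | C=C[C@@H]1CCCC(=O)[C@@]1(C)CCC(C)=O
F3 | step 5 | (2S,3S)-2-[(3R)-3-hydroxybutyl]-2-methyl-3-vinylcyclohexan-1-one | C=C[C@@H]1CCCC(=O)[C@@]1(C)CC[C@@H](C)O
F4 | step 15 | 2-{(6S,7S)-6-[(3R)-3-hydroxybutyl]-6-methyl-1,4-dioxaspiro[4.5]decan-7-yl}acetonitrile | N#CC[C@@H]1CCCC2(OCCO2)[C@@]1(C)CC[C@@H](C)O
F5 | step 15 | (2R)-4-[(6S,7S)-7-(cyanomethyl)-6-methyl-1,4-dioxaspiro[4.5]decan-6-yl]butan-2-yl 4-methylbenzenesulfonate | N#CC[C@@H]1CCCC2(OCCO2)[C@@]1(C)CC[C@@H](C)OS(=O)(=O)c3ccc(C)cc3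
F6 | step 15 | (5S,8S,10S)-4,4-(ethylenedioxy)-5,8-dimethyl-trans-decalin-9-carbonitrile (C9 epimers) | O1CCOC12CCC[C@H]3C(C#N)[C@@H](C)CC[C@]23C
F7 | step 17 | (5S,8S,9S,10S)-9-{[5-bromo-3-methoxy-2-(methoxymethoxy)phenyl]methyl}-4,4-(ethylenedioxy)-9-(hydroxymethyl)-5,8-dimethyl-trans-decalin | O1CCOC12CCC[C@H]3[C@](CO)(Cc4cc(Br)cc(OC)c4OCOC)[C@@H](C)CC[C@]23C
F8 | step 17 | [(5S,8S,9S,10S)-9-{[5-bromo-3-methoxy-2-(methoxymethoxy)phenyl]methyl}-4,4-(ethylenedioxy)-5,8-dimethyl-trans-decalin-9-yl]methyl trifluoromethanesulfonate | O1CCOC12CCC[C@H]3[C@](COS(=O)(=O)C(F)(F)F)(Cc4cc(Br)cc(OC)c4OCOC)[C@@H](C)CC[C@]23C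
F9 | step 20 | (5S,8S,9R,10S)-9-[(5-bromo-2-hydroxy-3-methoxyphenyl)methyl]-5,8,9-trimethyl-trans-decalin-4-one | O=C1CCC[C@H]2[C@](C)(Cc3cc(Br)cc(OC)c3O)[C@@H](C)CC[C@]12C
F10 | step 20 | 4-bromo-2-methoxy-6-{[(1R,2S,4aS,8aS)-1,2,4a-trimethyl-5-methylidenedecahydronaphthalen-1-yl]methyl}phenol | C=C1CCC[C@H]2[C@](C)(Cc3cc(Br)cc(OC)c3O)[C@@H](C)CC[C@]12C
A1 | alternative 1 | (R)-tert-butyldimethyl[(2-vinylcyclohex-2-en-1-yl)oxy]silane | CC(C)(C)[Si](C)(C)O[C@@H]1CCCC=C1C=C
A2 | alternative 1 | tiglic aldehyde, (E)-2-methylbut-2-enal | C/C=C(\C)C=O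
A3 | alternative 1 | (4R,8S,9R,10R)-4-[(tert-butyldimethylsilyl)oxy]-8,9-dimethyldecal-5-ene-9-carbaldehyde (skeleton numbering) | CC(C)(C)[Si](C)(C)O[C@@H]1CCC[C@H]2[C@](C)(C=O)[C@@H](C)CC=C12
A4 | alternative 2 | (2E,6S,7R,8E)-7-{[3-methoxy-5-(methoxycarbonyl)-2-(methoxymethoxy)phenyl]methyl}-3,6,7-trimethylundeca-2,8,10-trienal | O=C/C=C(\C)CC[C@H](C)[C@@](C)(Cc1cc(C(=O)OC)cc(OC)c1OCOC)/C=C/C=C
A5 | alternative 2 | methyl 3-{[(4S,5S,8S,9R,10S)-4-formyl-5,8,9-trimethyl-trans-decal-1-en-9-yl]methyl}-5-methoxy-4-(methoxymethoxy)benzoate (skeleton numbering) | O=C[C@H]1CC=C[C@H]2[C@](C)(Cc3cc(C(=O)OC)cc(OC)c3OCOC)[C@@H](C)CC[C@]12C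
A6 | alternative 3 | methyl 4-(benzyloxy)-3-methoxy-5-{[(1R,6S)-1,3,6-trimethyl-2-vinylcyclohex-2-en-1-yl]methyl}benzoate | C=CC1=C(C)CC[C@H](C)[C@@]1(C)Cc2cc(C(=O)OC)cc(OC)c2OCc3ccccc3
A7 | alternative 3 | acrolein, prop-2-enal | C=CC=O
A8 | alternative 3 | methyl 4-(benzyloxy)-3-{[(4R,5R,8S,9R)-4-formyl-5,8,9-trimethyldecal-1(10)-en-9-yl]methyl}-5-methoxybenzoate (skeleton numbering) | O=C[C@@H]1CCC=C2[C@](C)(Cc3cc(C(=O)OC)cc(OC)c3OCc4ccccc4)[C@@H](C)CC[C@]12C
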